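**Strategy.** The tetrahydropyran of the target is a di-tertiary ether: its oxygen is flanked by the fully substituted carbons C3 and C7 (chain numbering from C1 = CH2Cl). The route grows this ring from a three-membered one. A Sharpless-derived vinyl oxirane already holds C7 with its methyl group, the chain to ring A and the future ring oxygen. A rhodium carbenoid carrying the C3 methyl and an ester binds that oxygen, and the oxonium ylide undergoes a [2,3] shift that forms the C3–C4 bond and closes the dihydropyran in one operation. Ring A comes first, by asymmetric bromocyclisation of geranylacetone; afterwards the ester becomes the chlorohydrin and the C5=C6 alkene the C6 bromide.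

Key step: step 9

Remark on numbering: C1 = CH2Cl, C2 = CHOH, pyran = O/C3/C4/C5/C6/C7 (C6 = CHBr), C8–C9 = ethylene link, ring A = C10–C15 (C11 = C(OH)CH3, C14 = CHBr, C15 = C(CH3)2).

Remark on names: "RA" stands for the ring-A unit (1R,3R,6R)-3-bromo-2,2,6-trimethyl-6-(triethylsilyloxy)cyclohexyl.

Assumption: (E)-geranylacetone is bought as the pure E isomer, and the antipode of the bromocyclisation catalyst is the one that gives the (14R) series.

Step 1
Reactants: 1 (E)-geranylacetone
Product: 3 hydroxy ketone 4-[(1R,3R,6R)-3-bromo-6-hydroxy-2,2,6-trimethylcyclohexyl]butan-2-one, via bromo enol ether 2 (not isolated)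
Conditions: DBDMH (0.55 equiv), chiral BINOL-derived thiophosphoramide Lewis-base catalyst (10 mol %), toluene/CH2Cl2, −78 °C; then 1 M HCl, THF, 0 °C
Reagents that add atoms: 1,3-dibromo-5,5-dimethylhydantoin CC1(C)N(Br)C(=O)N(Br)C1=O; water O
Why: Catalytic asymmetric bromonium-induced polyene cyclisation, in which the chiral Lewis base delivers Br+ to one face of the terminal alkene (sets C14), the chair-like closure onto the E alkene sets C10 and C11 by anti addition, the ketone oxygen captures the C11 cation as enol ether 2, and mild acid hydrolysis should release the trans hydroxy ketone.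

Step 2
Reactants: 3 hydroxy ketone
Product: 4 silyl ether ketone 4-(RA)butan-2-one
Conditions: TESOTf, 2,6-lutidine, CH2Cl2, −78 → 0 °C
Reagents that add atoms: triethylsilyl trifluoromethanesulfonate CC[Si](CC)(CC)OS(=O)(=O)C(F)(F)F
Why: Silylation of the hindered tertiary alcohol with a silyl triflate and a weak hindered base, which should not enolise the ketone at low temperature; the cap prevents oxa-Michael closure in step 3 and O–H insertion in step 9.

Step 3
Reactants: 4 silyl ether ketone
Product: 5 (E)-enoate ethyl (2E)-3-methyl-5-(RA)pent-2-enoate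
Conditions: triethyl phosphonoacetate, NaH, THF, 0 °C → rt; minor Z isomer removed by chromatography
Reagents that add atoms: triethyl phosphonoacetate CCOC(=O)CP(=O)(OCC)OCC
Why: Horner–Wadsworth–Emmons olefination of the methyl ketone, in which the stabilised phosphonate anion should give mainly the E trisubstituted enoate that fixes the geometry needed for the epoxidation.

Step 4
Reactants: 5 (E)-enoate
Product: 6 allylic alcohol (2E)-3-methyl-5-(RA)pent-2-en-1-ol
Conditions: i-Bu2AlH (2.2 equiv), CH2Cl2, −78 °C; aq. potassium sodium tartrate (KNaC4H4O6)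
Reagents that add atoms: none
Why: 1,2-Reduction of the conjugated ester by the aluminium hydride at low temperature, which should leave the alkene geometry, the bromide and the silyl ether untouched.

Step 5
Reactants: 6 allylic alcohol
Product: 7 epoxy alcohol [(2S,3S)-3-methyl-3-[2-(RA)ethyl]oxiran-2-yl]methanol
Conditions: Ti(OiPr)4 (10 mol %), L-(+)-diethyl tartrate (12 mol %), t-BuOOH, 4 Å molecular sieves, CH2Cl2, −20 °C
Reagents that add atoms: tert-butyl hydroperoxide CC(C)(C)OO
Why: Sharpless asymmetric epoxidation, in which the titanium tartrate complex with the L-(+)-tartrate delivers oxygen to the face of the E allylic alcohol that gives the (2S,3S)-epoxy alcohol, so C7 (S) is set under reagent control irrespective of ring A.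

Step 6
Reactants: 7 epoxy alcohol
Product: 8 epoxy aldehyde (2R,3S)-3-methyl-3-[2-(RA)ethyl]oxirane-2-carbaldehyde
Conditions: TEMPO (10 mol %), PhI(OAc)2, CH2Cl2, rt
Reagents that add atoms: none
Why: Oxoammonium (TEMPO) oxidation of the primary alcohol should stop at the aldehyde and spare the trisubstituted oxirane and the silyl ether.

Step 7
Reactants: 8 epoxy aldehyde
Product: 9 vinyl oxirane (2S,3S)-2-methyl-2-[2-(RA)ethyl]-3-vinyloxirane
Conditions: Ph3PCH3Br, KN(SiMe3)2, THF, −78 → 0 °C
Reagents that add atoms: methyltriphenylphosphonium bromide C[P+](c1ccccc1)(c1ccccc1)c1ccccc1.[Br-]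
Why: Wittig methylenation with the salt-free ylide at low temperature, under which the oxirane stereocentres are not epimerisable.

Step 8
Reactants: 10 ethyl 2-methylacetoacetate
Product: 11 ethyl 2-diazopropanoate
Conditions: p-ABSA, DBU, MeCN, 0 °C → rt
Reagents that add atoms: 4-acetamidobenzenesulfonyl azide CC(=O)Nc1ccc(cc1)S(=O)(=O)N=[N+]=[N-]
Why: Deacylative diazo transfer (Regitz type), in which the enolate of the 2-methyl β-keto ester attacks the sulfonyl azide and the adduct fragments with transfer of the acetyl group to the sulfonamide, leaving the α-methyl diazo ester.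

Step 9
Reactants: 9 vinyl oxirane; 11 ethyl 2-diazopropanoate
Product: 13 dihydropyran ester ethyl (2S,6S)-2,6-dimethyl-6-[2-(RA)ethyl]-3,6-dihydro-2H-pyran-2-carboxylate, via oxiranium ylide 12 (not isolated)
Conditions: Rh2(OPiv)4 (2 mol %), CH2Cl2, −40 → 0 °C, 11 (3 equiv) added slowly by syringe pump
Reagents that add atoms: none
Why: The electrophilic rhodium carbenoid from 11 is intercepted by the oxirane oxygen of 9, and oxiranium ylide 12 rearranges by a concerted suprafacial [2,3]-sigmatropic shift in which the ylide carbon C3 bonds to the vinyl terminus C4 while the allylic O–C6 bond breaks, with release of the three-ring strain. The closest known reaction type is the oxonium-ylide [2,3] rearrangement of allylic ethers with metal carbenoids and its ring-expanding version with 2-vinyl oxetanes, 2-vinyl tetrahydrofurans and vinyl aziridines. The pyran closes through a five-centre envelope transition state fused to the oxirane, a three-atom ring enlargement (3 to 6) in which the former vinyl carbons C4 and C5 both become ring atoms and the new C5=C6 bond is necessarily cis. C7 keeps its Sharpless-derived configuration because its C–O bond is never broken; the new quaternary C3 is controlled by the ylide geometry, the carbenoid carbon lying on the oxirane face that carries the vinyl group and the C7 methyl (cis in the E-derived oxirane) with its ester exo, away from C7, so that the C3 methyl should end cis to the C7 methyl. The step needs ylide formation to beat cyclopropanation of the vinyl group, the [2,3] shift to beat deoxygenation and the [1,2] shift, and no 1,2-hydride migration to ethyl acrylate. These are addressed by the absence of any other alkene or free hydroxyl (silyl cap on C11–OH), by the allylic, strain-assisted ylide that should rearrange faster than it fragments, and by bulky pivalate ligands, low temperature and slow addition of 11.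

Step 10
Reactants: 13 dihydropyran ester
Product: 15 chloromethyl ketone 2-chloro-1-[(2S,6S)-2,6-dimethyl-6-[2-(RA)ethyl]-3,6-dihydro-2H-pyran-2-yl]ethan-1-one, via lithium hemiketal alkoxide 14 (not isolated)
Conditions: ICH2Cl, MeLi·LiBr, THF/Et2O, −78 °C; AcOH quench at −78 °C
Reagents that add atoms: chloroiodomethane ClCI
Why: Carbenoid homologation of an ester, in which LiCH2Cl (from iodine–lithium exchange) adds once to give tetrahedral alkoxide 14, stable at −78 °C, which collapses to the ketone only on acidic quench, so over-addition should be avoided and C3 and C7 are untouched.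

Step 11
Reactants: 15 chloromethyl ketone
Product: 16 chlorohydrin (1S)-2-chloro-1-[(2S,6S)-2,6-dimethyl-6-[2-(RA)ethyl]-3,6-dihydro-2H-pyran-2-yl]ethan-1-ol
Conditions: (S)-2-methyl-CBS-oxazaborolidine (20 mol %), catecholborane, toluene, −78 → −40 °C
Reagents that add atoms: none
Why: Corey–Bakshi–Shibata reduction, in which the oxazaborolidine binds the ketone anti to the quaternary pyran carbon (large group, CH2Cl small) and should deliver hydride to the face that gives the (S)-carbinol C2 under reagent control, while catecholborane at low temperature leaves the ring alkene alone.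

Step 12
Reactants: 16 chlorohydrin
Product: 17 bis-silyl ether, 16 with the C2 hydroxyl as its triethylsilyl ether
Conditions: TESOTf, 2,6-lutidine, CH2Cl2, −78 → 0 °C
Reagents that add atoms: triethylsilyl trifluoromethanesulfonate CC[Si](CC)(CC)OS(=O)(=O)C(F)(F)F
Why: Silylation under weakly basic conditions that cannot close the chlorohydrin to an epoxide; the bulky silyloxy side chain is then firmly equatorial at C3 and protects C2–OH from the bromination in step 14.

Step 13
Reactants: 17 bis-silyl ether
Product: 19 axial alcohol (2S,3S,6S)-6-[(1S)-2-chloro-1-(triethylsilyloxy)ethyl]-2,6-dimethyl-2-[2-(RA)ethyl]tetrahydro-2H-pyran-3-ol, via alkylborane 18 (not isolated)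
Conditions: BH3·THF, THF, 0 °C → rt; then 30% H2O2, aq. NaOH, 0 °C
Reagents that add atoms: hydrogen peroxide OO
Why: Hydroboration–oxidation, in which the equatorial C3 side chain places both ring methyls (C3, C7) axial on one face so that borane should add syn from the opposite face, the allylic C7–O bond steering boron to C6, and oxidation with retention gives the axial (6S) alcohol.

Step 14
Reactants: 19 axial alcohol
Product: 20 bromide, the bis(triethylsilyl) ether of the target (6R bromide)
Conditions: CBr4, P(n-Oct)3, toluene, 70 °C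
Reagents that add atoms: carbon tetrabromide BrC(Br)(Br)Br
Why: Appel-type bromination through the alkoxyphosphonium ion with SN2 inversion at C6 should give the equatorial bromide cis to the C7 methyl, the axial leaving group being gauche to the ring oxygen so that oxonium participation and ring contraction are disfavoured.

Step 15
Reactants: 20 bromide
Product: 21 target, (1S)-2-chloro-1-[(2S,5R,6S)-5-bromo-6-{2-[(1R,3R,6R)-3-bromo-6-hydroxy-2,2,6-trimethylcyclohexyl]ethyl}-2,6-dimethyltetrahydro-2H-pyran-2-yl]ethan-1-ol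
Conditions: HF·pyridine, pyridine/THF, 0 °C → rt
Reagents that add atoms: none
Why: Fluoride cleavage of both silyl ethers under mildly acidic conditions that should spare the chlorohydrin (no epoxide closure) and both secondary bromides, with no stereocentre touched.

**Compound list**

1 | (E)-geranylacetone, (5E)-6,10-dimethylundeca-5,9-dien-2-one | CC(=O)CC/C=C(\C)CCC=C(C)C | starting material
2 | bromo enol ether (4aR,6R,8aR)-6-bromo-2,5,5,8a-tetramethyl-4a,5,6,7,8,8a-hexahydro-4H-chromene | CC1(C)[C@H](Br)CC[C@@]2(C)OC(C)=CC[C@H]12 | intermediate (not isolated)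
3 | hydroxy ketone 4-[(1R,3R,6R)-3-bromo-6-hydroxy-2,2,6-trimethylcyclohexyl]butan-2-one | CC1(C)[C@H](Br)CC[C@@](C)(O)[C@@H]1CCC(C)=O | intermediate
4 | silyl ether ketone 4-(RA)butan-2-one | CC1(C)[C@H](Br)CC[C@@](C)(O[Si](CC)(CC)CC)[C@@H]1CCC(C)=O | intermediate
5 | (E)-enoate ethyl (2E)-3-methyl-5-(RA)pent-2-enoate | CC1(C)[C@H](Br)CC[C@@](C)(O[Si](CC)(CC)CC)[C@@H]1CC/C(C)=C/C(=O)OCC | intermediate
6 | allylic alcohol (2E)-3-methyl-5-(RA)pent-2-en-1-ol | CC1(C)[C@H](Br)CC[C@@](C)(O[Si](CC)(CC)CC)[C@@H]1CC/C(C)=C/CO | intermediate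
7 | epoxy alcohol [(2S,3S)-3-methyl-3-[2-(RA)ethyl]oxiran-2-yl]methanol | CC1(C)[C@H](Br)CC[C@@](C)(O[Si](CC)(CC)CC)[C@@H]1CC[C@]1(C)O[C@H]1CO | intermediate
8 | epoxy aldehyde (2R,3S)-3-methyl-3-[2-(RA)ethyl]oxirane-2-carbaldehyde | CC1(C)[C@H](Br)CC[C@@](C)(O[Si](CC)(CC)CC)[C@@H]1CC[C@]1(C)O[C@H]1C=O | intermediate
9 | vinyl oxirane (2S,3S)-2-methyl-2-[2-(RA)ethyl]-3-vinyloxirane | CC1(C)[C@H](Br)CC[C@@](C)(O[Si](CC)(CC)CC)[C@@H]1CC[C@]1(C)O[C@H]1C=C | intermediate
10 | ethyl 2-methylacetoacetate (ethyl 2-methyl-3-oxobutanoate) | CCOC(=O)C(C)C(C)=O | starting material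
11 | ethyl 2-diazopropanoate | CCOC(=O)C(C)=[N+]=[N-] | intermediate
12 | oxiranium ylide, 9 carrying the carbanion C(CH3)(CO2Et) on the oxirane oxygen | CC1(C)[C@H](Br)CC[C@@](C)(O[Si](CC)(CC)CC)[C@@H]1CC[C@]1(C)[O+]([C-](C)C(=O)OCC)[C@H]1C=C | intermediate (not isolated)
13 | dihydropyran ester ethyl (2S,6S)-2,6-dimethyl-6-[2-(RA)ethyl]-3,6-dihydro-2H-pyran-2-carboxylate | CC1(C)[C@H](Br)CC[C@@](C)(O[Si](CC)(CC)CC)[C@@H]1CC[C@]1(C)O[C@](C)(C(=O)OCC)CC=C1 | intermediate
14 | lithium hemiketal alkoxide, adduct of LiCH2Cl to the ester carbonyl of 13 | CC1(C)[C@H](Br)CC[C@@](C)(O[Si](CC)(CC)CC)[C@@H]1CC[C@]1(C)O[C@](C)(C([O-])(OCC)CCl)CC=C1.[Li+] | intermediate (not isolated)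
15 | chloromethyl ketone 2-chloro-1-[(2S,6S)-2,6-dimethyl-6-[2-(RA)ethyl]-3,6-dihydro-2H-pyran-2-yl]ethan-1-one | CC1(C)[C@H](Br)CC[C@@](C)(O[Si](CC)(CC)CC)[C@@H]1CC[C@]1(C)O[C@](C)(C(=O)CCl)CC=C1 | intermediate
16 | chlorohydrin (1S)-2-chloro-1-[(2S,6S)-2,6-dimethyl-6-[2-(RA)ethyl]-3,6-dihydro-2H-pyran-2-yl]ethan-1-ol | CC1(C)[C@H](Br)CC[C@@](C)(O[Si](CC)(CC)CC)[C@@H]1CC[C@]1(C)O[C@](C)([C@H](O)CCl)CC=C1 | intermediate
17 | bis-silyl ether, 16 with C2–OH as triethylsilyl ether | CC1(C)[C@H](Br)CC[C@@](C)(O[Si](CC)(CC)CC)[C@@H]1CC[C@]1(C)O[C@](C)([C@H](O[Si](CC)(CC)CC)CCl)CC=C1 | intermediate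
18 | alkylborane, 17 with BH2 on C6 (face opposite the ring methyls) and H on C5 | CC1(C)[C@H](Br)CC[C@@](C)(O[Si](CC)(CC)CC)[C@@H]1CC[C@]1(C)O[C@](C)([C@H](O[Si](CC)(CC)CC)CCl)CC[C@@H]1B | intermediate (not isolated)
19 | axial alcohol (2S,3S,6S)-6-[(1S)-2-chloro-1-(triethylsilyloxy)ethyl]-2,6-dimethyl-2-[2-(RA)ethyl]tetrahydro-2H-pyran-3-ol | CC1(C)[C@H](Br)CC[C@@](C)(O[Si](CC)(CC)CC)[C@@H]1CC[C@]1(C)O[C@](C)([C@H](O[Si](CC)(CC)CC)CCl)CC[C@@H]1O | intermediate
20 | bromide, bis(triethylsilyl) ether of the target (6R) | CC1(C)[C@H](Br)CC[C@@](C)(O[Si](CC)(CC)CC)[C@@H]1CC[C@]1(C)O[C@](C)([C@H](O[Si](CC)(CC)CC)CCl)CC[C@H]1Br | intermediate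
21 | target CNP0182369.1, (1S)-2-chloro-1-[(2S,5R,6S)-5-bromo-6-{2-[(1R,3R,6R)-3-bromo-6-hydroxy-2,2,6-trimethylcyclohexyl]ethyl}-2,6-dimethyltetrahydro-2H-pyran-2-yl]ethan-1-ol | CC1(C)[C@H](Br)CC[C@@](C)(O)[C@@H]1CC[C@]1(C)O[C@](C)([C@H](O)CCl)CC[C@H]1Br | target

**Step count and risks**

Total: 15 steps. Longest linear sequence: 14 steps (steps 1–7 and 9–15 from geranylacetone); step 8 is a one-step side branch.

Most likely to fail:

1. Step 9 (key step). The ylide may collapse by oxygen transfer, deoxygenating the oxirane to the diene. The carbenoid may instead cyclopropanate the vinyl group or undergo 1,2-hydride shift. The ylide carbon may also bond with the wrong face, so that the C3 epimer dominates. The fallback sets out from 9 and comes back at 21; it closes the same C3–C4 bond by enolate alkylation and fixes C6 stereospecifically. Hydroboration of the vinyl group of 9 with 9-BBN (then H2O2, aq. NaOH) should give epoxy alcohol F1. CBr4/PPh3/2,6-lutidine should give bromo epoxide F2. Li2NiBr4 in THF should open the oxirane at the secondary carbon C6 with inversion to give anti bromohydrin F3, with the C6 bromide in the target configuration and a free C7 tertiary alcohol. Rh2(OAc)4-catalysed O–H insertion of 11 should give lactate ether F4 (either epimer at the lactate carbon serves). KN(SiMe3)2 in THF at −78 °C should close the ring by 6-exo-tet alkylation of the ester enolate at C4 to give bromo ester F5. Chloromethylation as in step 10 should give chloromethyl ketone F6, reduction as in step 11 chlorohydrin F7, and HF·pyridine then gives 21.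

2. Step 13. Boron may add to the less hindered C5 instead of C6, or from the face that carries the two methyl groups if the ring does not adopt the expected half-chair. The fallback sets out from 17 and comes back at 19. mCPBA/NaHCO3 should epoxidise C5=C6 from the face opposite the axial methyls to give epoxide F8. Et2Al(TMP) (diethylaluminium 2,2,6,6-tetramethylpiperidide) in toluene at 0 °C should isomerise it, by removal of the only available β-hydrogen (at C4), to allylic alcohol F9 with C4=C5 and the C6 oxygen unchanged. Diimide (potassium azodicarboxylate KO2CN=NCO2K, AcOH, MeOH) should saturate the alkene without touching C–Br or C–Cl to give 19.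

3. Step 1. The chiral Lewis-base catalysis is established with arene-terminated polyenes and may give poor enantiofacial discrimination with carbonyl termination, or the C11 cation may lose a proton instead of being captured. The fallback sets out from 1 and comes back at 3. Racemic cyclisation with Et2SBr·SbBrCl5 (BDSB) in MeNO2 at −25 °C and the same acid hydrolysis should give 3 together with ent-hydroxy ketone F11 (formed via ent-enol ether F10 alongside 2). The enantiomers are then separated by preparative chromatography on a chiral stationary phase.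

**Further compounds**

F1 | step 9 | epoxy alcohol 2-[(2S,3S)-3-methyl-3-[2-(RA)ethyl]oxiran-2-yl]ethan-1-ol | CC1(C)[C@H](Br)CC[C@@](C)(O[Si](CC)(CC)CC)[C@@H]1CC[C@]1(C)O[C@H]1CCO
F2 | step 9 | bromo epoxide, F1 with CH2Br in place of CH2OH | CC1(C)[C@H](Br)CC[C@@](C)(O[Si](CC)(CC)CC)[C@@H]1CC[C@]1(C)O[C@H]1CCBr
F3 | step 9 | anti bromohydrin, C4/C6 dibromide with free C7 tertiary alcohol | CC1(C)[C@H](Br)CC[C@@](C)(O[Si](CC)(CC)CC)[C@@H]1CC[C@](C)(O)[C@H](Br)CCBr
F4 | step 9 | lactate ether, F3 with C7–O–CH(CH3)CO2Et | CC1(C)[C@H](Br)CC[C@@](C)(O[Si](CC)(CC)CC)[C@@H]1CC[C@](C)(OC(C)C(=O)OCC)[C@H](Br)CCBr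
F5 | step 9 | bromo ester ethyl (2S,5R,6S)-5-bromo-2,6-dimethyl-6-[2-(RA)ethyl]tetrahydro-2H-pyran-2-carboxylate | CC1(C)[C@H](Br)CC[C@@](C)(O[Si](CC)(CC)CC)[C@@H]1CC[C@]1(C)O[C@](C)(C(=O)OCC)CC[C@H]1Br
F6 | step 9 | chloromethyl ketone of F5 | CC1(C)[C@H](Br)CC[C@@](C)(O[Si](CC)(CC)CC)[C@@H]1CC[C@]1(C)O[C@](C)(C(=O)CCl)CC[C@H]1Br
F7 | step 9 | chlorohydrin, the C11 triethylsilyl ether of the target | CC1(C)[C@H](Br)CC[C@@](C)(O[Si](CC)(CC)CC)[C@@H]1CC[C@]1(C)O[C@](C)([C@H](O)CCl)CC[C@H]1Br
F8 | step 13 | epoxide, 17 epoxidised at C5=C6 on the face opposite the ring methyls | CC1(C)[C@H](Br)CC[C@@](C)(O[Si](CC)(CC)CC)[C@@H]1CC[C@]1(C)O[C@](C)([C@H](O[Si](CC)(CC)CC)CCl)C[C@@H]2O[C@@H]21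
F9 | step 13 | allylic alcohol, C4=C5 alkene with C6–OH as in 19 | CC1(C)[C@H](Br)CC[C@@](C)(O[Si](CC)(CC)CC)[C@@H]1CC[C@]1(C)O[C@](C)([C@H](O[Si](CC)(CC)CC)CCl)C=C[C@@H]1O
F10 | step 1 | ent-enol ether (4aS,6S,8aS)-6-bromo-2,5,5,8a-tetramethyl-4a,5,6,7,8,8a-hexahydro-4H-chromene | CC1(C)[C@@H](Br)CC[C@]2(C)OC(C)=CC[C@@H]12
F11 | step 1 | ent-hydroxy ketone 4-[(1S,3S,6S)-3-bromo-6-hydroxy-2,2,6-trimethylcyclohexyl]butan-2-one | CC1(C)[C@@H](Br)CC[C@](C)(O)[C@H]1CCC(C)=O
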